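**Plan**

- Retrosynthesis: the C15/C19 esters and a C2 ester are cut last. The exocyclic C8=C17 alkene is traced back to a ring B Δ7 alkene (1,3-transposition), and the C20 methyl to an angular formyl group. Ring B is then cut at C5–C6 and C9–C10 into a ring A cyclohexenecarbaldehyde and an acyclic trienoate.
- Enabling feature: ring B (C5–C10) is a cyclohexane whose fusion bond C5–C10 can act as the 2π unit and C6–C9 as the 4π unit. Because C10 carries the one-carbon branch C20, the ring A alkene C5=C10 can be conjugated to a formyl chromophore and photoisomerised to a strained (E)-cyclohexene, which adds the diene to give the trans-decalin directly.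
- Forward order: ring A first (epoxide/malonate lactone, methylation, lactol, ozonolysis–intramolecular aldol condensation); the diene chain from methyl geranate (ozonolysis, two Wittig reactions); ring B by the photochemical Diels–Alder union; then adjustment of C20, C8=C17 and the esters.
- Stereochemistry: C2 from the (R)-epoxide; C4 from the trans-selective lactone methylation; C5/C10 from the E geometry of the photogenerated alkene, its sense fixed by C2 and C4; C9 from the 6E diene geometry and formyl-endo addition; 13E carried over from methyl geranate.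

Key step: step 9

Remark: methyl geranate is taken as the pure 2E isomer. Bicyclic compounds are named on the labdane skeleton (C17 on C8, C18 = 4α-methyl, C19 = 4β-carboxyl carbon, C20 on C10), and fragment atoms are cited by the labdane numbers they become.

**Route**

Step 1
Reactants: 1 (R)-2-(but-3-en-1-yl)oxirane; 2 tert-butyl methyl malonate
Product: 3 tert-butyl (5R)-5-(but-3-en-1-yl)-2-oxooxolane-3-carboxylate (both C3 epimers)
Conditions: NaOMe, MeOH, 65 °C; AcOH
Reagents that add atoms: none
Why: Malonate alkylation by SN2 opening of the epoxide at its CH2 terminus, then lactonisation of the alkoxide onto the methyl ester (the tert-butyl ester is too hindered), so the C–O stereocentre of 1 (future C2) is carried over unchanged.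

Step 2
Reactants: 3 tert-butyl (5R)-5-(but-3-en-1-yl)-2-oxooxolane-3-carboxylate
Product: 4 tert-butyl (3S,5R)-5-(but-3-en-1-yl)-3-methyl-2-oxooxolane-3-carboxylate
Conditions: NaH, THF, 0 °C; MeI, 0 → 20 °C
Reagents that add atoms: iodomethane, CI
Why: C-Methylation of the stabilised lactone enolate; iodomethane should approach trans to the C5 butenyl group, which sets the quaternary centre (future C4: methyl trans, ester cis to the side chain), the minor cis isomer being removed by chromatography.

Step 3
Reactants: 4 tert-butyl (3S,5R)-5-(but-3-en-1-yl)-3-methyl-2-oxooxolane-3-carboxylate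
Product: 5 tert-butyl (3S,5R)-5-(but-3-en-1-yl)-2-hydroxy-3-methyloxolane-3-carboxylate (anomers)
Conditions: i-Bu2AlH (1.1 equiv), CH2Cl2, −78 °C
Reagents that add atoms: none
Why: Partial reduction of a γ-lactone to the lactol (stable aluminium hemiacetal at −78 °C), chemoselective because the neopentyl tert-butyl ester is far less electrophilic; no stereocentre is touched.

Step 4
Reactants: 5 tert-butyl (3S,5R)-5-(but-3-en-1-yl)-2-hydroxy-3-methyloxolane-3-carboxylate
Product: 7 tert-butyl (1S,5R)-3-formyl-5-hydroxy-1-methylcyclohex-2-ene-1-carboxylate, via lactol aldehyde 6 (not isolated)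
Conditions: O3, CH2Cl2, −78 °C; PPh3; then Bn2NH·CF3CO2H (20 mol %), toluene, 50 °C
Reagents that add atoms: ozone, [O-][O+]=O
Why: Ozonolysis unmasks the C20 aldehyde, and amine-salt-catalysed intramolecular aldol condensation closes ring A as the conjugated enal (the enamine of the only enolisable aldehyde attacks the α-quaternary aldehyde released from the lactol, 6-exo-trig, then dehydration); C2 and C4 are not enolisable and keep their configuration.

Step 5
Reactants: 7 tert-butyl (1S,5R)-3-formyl-5-hydroxy-1-methylcyclohex-2-ene-1-carboxylate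
Product: 8 tert-butyl (1S,5R)-5-acetoxy-3-formyl-1-methylcyclohex-2-ene-1-carboxylate
Conditions: Ac2O, pyridine, DMAP (cat.), CH2Cl2, 0 → 20 °C
Reagents that add atoms: acetic anhydride, CC(=O)OC(C)=O
Why: Standard DMAP-catalysed acylation masks the C2 hydroxyl, which could otherwise add to the strained alkene of step 9, as an ester that the final saponification removes.

Step 6
Reactants: 9 methyl geranate, methyl (2E)-3,7-dimethylocta-2,6-dienoate
Product: 10 methyl (2E)-3-methyl-6-oxohex-2-enoate
Conditions: O3 (1 equiv), CH2Cl2, pyridine, −78 °C; Me2S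
Reagents that add atoms: ozone, [O-][O+]=O
Why: Chemoselective ozonolysis; the electron-rich trisubstituted C6=C7 alkene reacts far faster than the conjugated enoate, so the (2E)-enoate (future 13E) survives.

Step 7
Reactants: 10 methyl (2E)-3-methyl-6-oxohex-2-enoate
Product: 11 methyl (2E,6E)-3,7-dimethyl-8-oxoocta-2,6-dienoate
Conditions: Ph3P=C(CH3)CHO, toluene, 90 °C
Reagents that add atoms: 2-(triphenylphosphoranylidene)propanal, CC(C=O)=P(c1ccccc1)(c1ccccc1)c1ccccc1
Why: Wittig reaction with a stabilised formyl ylide, which should give the (E)-2-methyl-2-enal (chain trans to CHO).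

Step 8
Reactants: 11 methyl (2E,6E)-3,7-dimethyl-8-oxoocta-2,6-dienoate
Product: 12 methyl (2E,6E)-3,7-dimethylnona-2,6,8-trienoate
Conditions: Ph3PCH3Br, KN(SiMe3)2, THF, 0 °C; then 11, −78 → 0 °C
Reagents that add atoms: methyltriphenylphosphonium bromide, C[P+](c1ccccc1)(c1ccccc1)c1ccccc1.[Br-]
Why: Wittig methylenation of the aldehyde (1,2-addition of the non-stabilised ylide, esters untouched) gives the diene with the 6E geometry (C11 trans to the vinyl group) retained.

Step 9
Reactants: 8 tert-butyl (1S,5R)-5-acetoxy-3-formyl-1-methylcyclohex-2-ene-1-carboxylate; 12 methyl (2E,6E)-3,7-dimethylnona-2,6,8-trienoate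
Product: 14 19-tert-butyl 15-methyl (13E)-2α-acetoxy-20-oxolabda-7,13-diene-15,19-dioate (trans-decalin: 5α-H, 9α-H, 10β-CHO), via twisted (E)-cyclohexene enal 13 (not isolated)
Conditions: hν (350 nm, Pyrex), 12 (4 equiv), CH2Cl2, −78 °C
Reagents that add atoms: none
Why: n→π* excitation of enal 8 (the only chromophore above 340 nm), intersystem crossing and twisting about C5=C10 give the ground-state (E)-cyclohexene 13, whose strain is released in a thermal suprafacial [4+2] addition of the s-cis diene unit C6=C7–C8=C9 of 12; the closest known reaction type is the photochemical trans-selective Diels–Alder reaction of 1-acetylcyclohexene and of cyclohept-2-enones with 1,3-dienes through their (E)-isomers. Ring B (six-membered) closes by this intermolecular [4π+2π] cycloaddition, which forms C5–C6 and C9–C10 in one operation. C5 and C10: because C1 and C4 are trans on the (E)-alkene, suprafacial addition gives the trans ring fusion (5α-H, 10β-CHO), and the twist sense that reacts is set by C2 and C4, since only one helical form keeps 2-OAc and 4-CH3 equatorial-like (the other places OAc, CH3 and CHO syn-axial). C9: set by the 6E geometry of 12 (C11 "outside") together with the formyl-endo transition state, which puts C11 cis to C20. The step needs regioselectivity (C6 to C5, C9 to C10), which should follow from attack of the unsubstituted diene terminus C6 on the electrophilic β-carbon C5 ("ortho" orientation of a 1,2-dialkyl diene, also the less hindered pairing), and chemoselectivity, which rests on the diene and both ester alkenes being transparent at 350 nm and on the enoate being neither a competent diene nor dienophile here.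

Step 10
Reactants: 14 19-tert-butyl 15-methyl (13E)-2α-acetoxy-20-oxolabda-7,13-diene-15,19-dioate
Product: 16 19-tert-butyl 15-methyl (13E)-2α-acetoxylabda-7,13-diene-15,19-dioate, via tosylhydrazone 15 (not isolated)
Conditions: TsNHNH2, EtOH, 60 °C; then catecholborane, CHCl3, 0 °C; NaOAc·3H2O, 60 °C
Reagents that add atoms: none
Why: Wolff–Kishner-type deoxygenation under mild conditions; the tosylhydrazone is reduced by catecholborane and acetate triggers loss of sulfinate and N2 from the diazene, turning the angular CHO into the C20 methyl without touching esters, alkenes or stereocentres.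

Step 11
Reactants: 16 19-tert-butyl 15-methyl (13E)-2α-acetoxylabda-7,13-diene-15,19-dioate
Product: 17 19-tert-butyl 15-methyl (13E)-2α-acetoxy-7ξ-chlorolabda-8(17),13-diene-15,19-dioate (C7 epimers)
Conditions: PhSeCl (10 mol %), N-chlorosuccinimide, CH2Cl2, 20 °C
Reagents that add atoms: N-chlorosuccinimide, O=C1CCC(=O)N1Cl
Why: Selenium-catalysed ene-type allylic chlorination of the only electron-rich alkene; addition of PhSeCl across C7=C8, oxidation by the N-chloroimide and syn-elimination towards the C17 methyl should give the C7 chloride with the alkene transposed to C8=C17, and the C7 configuration is irrelevant because C7 becomes CH2 in step 12.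

Step 12
Reactants: 17 19-tert-butyl 15-methyl (13E)-2α-acetoxy-7ξ-chlorolabda-8(17),13-diene-15,19-dioate
Product: 18 19-tert-butyl 15-methyl (13E)-2α-acetoxylabda-8(17),13-diene-15,19-dioate
Conditions: Pd(OAc)2 (5 mol %), n-Bu3P, HCO2NH4, 1,4-dioxane, 80 °C
Reagents that add atoms: none
Why: Palladium-catalysed formate hydrogenolysis of an allylic chloride; ionisation by zerovalent palladium gives one π-allyl complex from both C7 epimers, and hydride from the palladium formate is delivered to the more substituted terminus C7, leaving the exocyclic C8=C17 alkene.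

Step 13
Reactants: 18 19-tert-butyl 15-methyl (13E)-2α-acetoxylabda-8(17),13-diene-15,19-dioate
Product: 20 hypoxyterpoid A, (13E)-2α-hydroxylabda-8(17),13-diene-15,19-dioic acid, via trimethylsilyl ester 19 (not isolated)
Conditions: Me3SiOTf, 2,6-lutidine, CH2Cl2, 0 °C; then LiOH, THF–MeOH–H2O, 40 °C; aq. HCl to pH 3
Reagents that add atoms: lithium hydroxide, [Li+].[OH-]
Why: The silyl triflate cleaves the hindered tert-butyl ester by alkyl–oxygen fission (loss of isobutene, no attack at the neopentyl carbonyl needed), and in-flask saponification then hydrolyses the silyl ester, the C15 methyl ester and the C2 acetate without disturbing the exocyclic alkene or the 13E geometry.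

**Compound list**

1 | (R)-2-(but-3-en-1-yl)oxirane | C=CCC[C@@H]1CO1 | starting material
2 | tert-butyl methyl malonate | COC(=O)CC(=O)OC(C)(C)C | starting material
3 | tert-butyl (5R)-5-(but-3-en-1-yl)-2-oxooxolane-3-carboxylate (C3 epimers) | C=CCC[C@@H]1CC(C(=O)OC(C)(C)C)C(=O)O1 | intermediate
4 | tert-butyl (3S,5R)-5-(but-3-en-1-yl)-3-methyl-2-oxooxolane-3-carboxylate | C=CCC[C@@H]1C[C@](C)(C(=O)OC(C)(C)C)C(=O)O1 | intermediate
5 | tert-butyl (3S,5R)-5-(but-3-en-1-yl)-2-hydroxy-3-methyloxolane-3-carboxylate (anomers) | C=CCC[C@@H]1C[C@](C)(C(=O)OC(C)(C)C)C(O)O1 | intermediate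
6 | tert-butyl (3S,5R)-2-hydroxy-3-methyl-5-(3-oxopropyl)oxolane-3-carboxylate | O=CCC[C@@H]1C[C@](C)(C(=O)OC(C)(C)C)C(O)O1 | intermediate
7 | tert-butyl (1S,5R)-3-formyl-5-hydroxy-1-methylcyclohex-2-ene-1-carboxylate | O=CC1=C[C@@](C)(C(=O)OC(C)(C)C)C[C@H](O)C1 | intermediate
8 | tert-butyl (1S,5R)-5-acetoxy-3-formyl-1-methylcyclohex-2-ene-1-carboxylate | O=CC1=C[C@@](C)(C(=O)OC(C)(C)C)C[C@H](OC(C)=O)C1 | intermediate
9 | methyl geranate, methyl (2E)-3,7-dimethylocta-2,6-dienoate | CC(C)=CCC/C(C)=C/C(=O)OC | starting material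
10 | methyl (2E)-3-methyl-6-oxohex-2-enoate | O=CCC/C(C)=C/C(=O)OC | intermediate
11 | methyl (2E,6E)-3,7-dimethyl-8-oxoocta-2,6-dienoate | O=C/C(C)=C/CC/C(C)=C/C(=O)OC | intermediate
12 | methyl (2E,6E)-3,7-dimethylnona-2,6,8-trienoate | C=C/C(C)=C/CC/C(C)=C/C(=O)OC | intermediate
13 | (E)-ring-alkene isomer of 8 (twisted trans-cyclohexene, C1 and C4 trans across C5=C10) | O=CC/1=C\[C@@](C)(C(=O)OC(C)(C)C)C[C@H](OC(C)=O)C1 | intermediate
14 | 19-tert-butyl 15-methyl (13E)-2α-acetoxy-20-oxolabda-7,13-diene-15,19-dioate (5α-H, 9α-H, 10β-CHO, 4β-CO2tBu) | CC1=CC[C@@H]2[C@](C=O)(C[C@@H](OC(C)=O)C[C@]2(C)C(=O)OC(C)(C)C)[C@H]1CC/C(C)=C/C(=O)OC | intermediate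
15 | 20-(4-methylbenzenesulfonyl)hydrazone of 14 | CC1=CC[C@@H]2[C@](C=NNS(=O)(=O)c3ccc(C)cc3)(C[C@@H](OC(C)=O)C[C@]2(C)C(=O)OC(C)(C)C)[C@H]1CC/C(C)=C/C(=O)OC | intermediate
16 | 19-tert-butyl 15-methyl (13E)-2α-acetoxylabda-7,13-diene-15,19-dioate | CC1=CC[C@@H]2[C@](C)(C[C@@H](OC(C)=O)C[C@]2(C)C(=O)OC(C)(C)C)[C@H]1CC/C(C)=C/C(=O)OC | intermediate
17 | 19-tert-butyl 15-methyl (13E)-2α-acetoxy-7ξ-chlorolabda-8(17),13-diene-15,19-dioate | C=C1C(Cl)C[C@@H]2[C@](C)(C[C@@H](OC(C)=O)C[C@]2(C)C(=O)OC(C)(C)C)[C@H]1CC/C(C)=C/C(=O)OC | intermediate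
18 | 19-tert-butyl 15-methyl (13E)-2α-acetoxylabda-8(17),13-diene-15,19-dioate | C=C1CC[C@@H]2[C@](C)(C[C@@H](OC(C)=O)C[C@]2(C)C(=O)OC(C)(C)C)[C@H]1CC/C(C)=C/C(=O)OC | intermediate
19 | 15-methyl 19-trimethylsilyl (13E)-2α-acetoxylabda-8(17),13-diene-15,19-dioate | C=C1CC[C@@H]2[C@](C)(C[C@@H](OC(C)=O)C[C@]2(C)C(=O)O[Si](C)(C)C)[C@H]1CC/C(C)=C/C(=O)OC | intermediate
20 | hypoxyterpoid A, (1S,3R,4aR,5S,8aR)-5-[(3E)-4-carboxy-3-methylbut-3-en-1-yl]-3-hydroxy-1,4a-dimethyl-6-methylidenedecahydronaphthalene-1-carboxylic acid | C=C1CC[C@@H]2[C@](C)(C[C@@H](O)C[C@]2(C)C(=O)O)[C@H]1CC/C(C)=C/C(=O)O | target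

**Count and risks**

Total steps: 13. Longest linear sequence: 10 (steps 1–5, then 9–13); the diene branch is steps 6–8.

Steps most likely to fail:

1. Step 9. The (E)-cyclohexene may revert to 8 faster than it is captured bimolecularly, the excited enal may pass its triplet energy to the diene (E/Z scrambling of 12), or endo/exo and regiochemical discrimination may be poor. The fallback makes the capture intramolecular and sets out from 12 and 7. Saponification of 12 (LiOH, THF–H2O) would give (2E,6E)-3,7-dimethylnona-2,6,8-trienoic acid F1. Esterification with the free alcohol 7 (DCC, DMAP, CH2Cl2) would give the trienoyl ester F2. Irradiation of F2 (350 nm, dilute CH2Cl2, −78 °C) should deliver, by tethered trapping of the (E)-alkene, the ten-membered C15→2α-O lactone of the adduct F3. Methanolysis (NaOMe, MeOH) would open it to the 2α-hydroxy 15-methyl ester F4, and acetylation (Ac2O, pyridine) returns to the route at 14.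

2. Step 11. Proton loss may occur from C9 instead of C17 (giving the tetrasubstituted alkene), or chlorination may occur at another allylic site. The fallback sets out from 16. Allylic oxidation at the methyl group on the more substituted alkene carbon (SeO2 cat., t-BuOOH, CH2Cl2) would give the 17-hydroxy-Δ7 compound F5. Mitsunobu displacement with 2-nitrobenzenesulfonohydrazide (PPh3, diethyl azodicarboxylate, THF, −30 → 20 °C) forms the allylic diazene, whose sigmatropic loss of N2 transposes the alkene, returning to the route at 18 (step 12 is bypassed).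

3. Step 10. Hydrazone formation may be incomplete at the neopentyl angular aldehyde, or the diazene may fragment instead of giving the methyl group. The fallback sets out from 14. Thioacetalisation (HSCH2CH2SH, Zn(OTf)2 cat., CH2Cl2) would give the 20-(1,3-dithiolane) F6, and radical desulfurisation (n-Bu3SnH, AIBN, toluene, 110 °C) returns to the route at 16.

**Further compounds**

F1 | step 9 | (2E,6E)-3,7-dimethylnona-2,6,8-trienoic acid | C=C/C(C)=C/CC/C(C)=C/C(=O)O
F2 | step 9 | tert-butyl (1S,5R)-5-{[(2E,6E)-3,7-dimethylnona-2,6,8-trienoyl]oxy}-3-formyl-1-methylcyclohex-2-ene-1-carboxylate | O=CC1=C[C@@](C)(C(=O)OC(C)(C)C)C[C@H](OC(=O)/C=C(C)/CC/C=C(C)/C=C)C1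
F3 | step 9 | 19-tert-butyl (13E)-2α-hydroxy-20-oxolabda-7,13-diene-15,19-dioate 15,2-lactone (ten-membered lactone) | CC1=CC[C@@H]2[C@](C=O)(C[C@@H](O%10)C[C@]2(C)C(=O)OC(C)(C)C)[C@H]1CC/C(C)=C/C%10=O
F4 | step 9 | 19-tert-butyl 15-methyl (13E)-2α-hydroxy-20-oxolabda-7,13-diene-15,19-dioate | CC1=CC[C@@H]2[C@](C=O)(C[C@@H](O)C[C@]2(C)C(=O)OC(C)(C)C)[C@H]1CC/C(C)=C/C(=O)OC
F5 | step 11 | 19-tert-butyl 15-methyl (13E)-2α-acetoxy-17-hydroxylabda-7,13-diene-15,19-dioate | OCC1=CC[C@@H]2[C@](C)(C[C@@H](OC(C)=O)C[C@]2(C)C(=O)OC(C)(C)C)[C@H]1CC/C(C)=C/C(=O)OC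
F6 | step 10 | 19-tert-butyl 15-methyl (13E)-2α-acetoxy-20-(1,3-dithiolan-2-yl)-20-norlabda-7,13-diene-15,19-dioate (dithiolane of 14) | CC1=CC[C@@H]2[C@](C3SCCS3)(C[C@@H](OC(C)=O)C[C@]2(C)C(=O)OC(C)(C)C)[C@H]1CC/C(C)=C/C(=O)OC
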